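## Retrosynthetic overview

1. Last C–C bond: C2'–C3' of the side chain, by B-alkyl Suzuki coupling of a ring vinyl fragment (9) with an (E)-alkenyl iodide carrying the rest of the chain (15); both silyl groups come off last.
2. The vinyl group comes from a C1' aldehyde, which comes from the trans-1,3-diol 6; the gem-dimethyl carbon is completed by cyclopropanation and hydrogenolysis of a ring alkene.
3. The only ring (the cyclohexane) is closed by ring-closing metathesis of an acyclic diene that already holds both stereocentres.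
4. Both stereocentres come from geraniol: Sharpless epoxidation fixes the carbinol carbon, and anti SN2 opening of the epoxide at C2 by an isopropenyl cuprate fixes the ring CH. This reproduces the anti C/O addition across the E-alkene that gives the natural trans arrangement.
5. The side chain also comes from geraniol: silylation, SeO2 oxidation, bromide, propargylation, methylation, hydrozirconation–iodination.

Assumption: reagents made in situ (cuprate, ylide, 1,3-dilithiopropyne, B-alkyl-9-BBN) belong to the step that uses them.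

## Route

### Ring fragment

**Step 1**
Reactants: 1, geraniol
Product: 2, [(2S,3S)-3-methyl-3-(4-methylpent-3-en-1-yl)oxiran-2-yl]methanol
Conditions: Ti(OiPr)4 (5 mol %), L-(+)-DET (7.5 mol %), t-BuOOH, 4 Å MS, CH2Cl2, −20 °C
Reagents that add atoms: tert-butyl hydroperoxide, CC(C)(C)OO
Why: Katsuki–Sharpless asymmetric epoxidation of the allylic alcohol only; L-(+)-DET gives the (2S,3S)-epoxide, and C3 becomes the ring carbinol carbon.

**Step 2**
Reactants: 2
Product: 3, (2R,3S)-3,7-dimethyl-2-(prop-1-en-2-yl)oct-6-ene-1,3-diol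
Conditions: isopropenylMgBr (4 equiv), CuI (20 mol %), THF, −40 → 0 °C
Reagents that add atoms: isopropenylmagnesium bromide, CC(=C)[Mg]Br
Why: Cu-catalysed SN2 epoxide opening at the secondary C2 (C3 is fully substituted) with inversion, which sets the ring CH centre anti to the untouched tertiary C–O bond.

**Step 3**
Reactants: 3
Product: 4, (1S,2R)-2-(hydroxymethyl)-1,3-dimethylcyclohex-3-en-1-ol
Conditions: Grubbs II (5 mol %), toluene (0.01 M), 80 °C, isobutene lost
Reagents that add atoms: none
Why: Ring-closing metathesis; the catalyst loads on the prenyl-type terminus and closes onto the isopropenyl group to give the trisubstituted cyclohexene without touching either stereocentre.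

**Step 4**
Reactants: 4
Product: 5, (2R,3S)-2-(hydroxymethyl)-1,3-dimethylbicyclo[4.1.0]heptan-3-ol (mixture at the cyclopropane carbons)
Conditions: Et2Zn, CH2I2, CH2Cl2, 0 °C → rt
Reagents that add atoms: diiodomethane, ICI
Why: Simmons–Smith (Furukawa) cyclopropanation assisted by the zinc alkoxides; the cyclopropane configuration does not matter because it is erased in step 5.

**Step 5**
Reactants: 5
Product: 6, (1S,2R)-2-(hydroxymethyl)-1,3,3-trimethylcyclohexan-1-ol
Conditions: H2 (4 atm), PtO2, AcOH, rt
Reagents that add atoms: none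
Why: Cyclopropane hydrogenolysis at the least hindered CH2–CH bond turns the bridging CH2 into the second methyl, giving the gem-dimethyl carbon.

**Step 6**
Reactants: 6
Product: 7, (1S,2S)-2-hydroxy-2,6,6-trimethylcyclohexane-1-carbaldehyde
Conditions: Dess–Martin periodinane, NaHCO3, CH2Cl2, 0 °C → rt
Reagents that add atoms: none
Why: Only the primary alcohol can be oxidised; buffered, base-free conditions avoid retro-aldol and epimerisation of the α-CH.

**Step 7**
Reactants: 7
Product: 8, (1S,2S)-2,6,6-trimethyl-2-[(triethylsilyl)oxy]cyclohexane-1-carbaldehyde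
Conditions: TESOTf, 2,6-lutidine, CH2Cl2, −78 °C
Reagents that add atoms: triethylsilyl triflate, CC[Si](CC)(CC)OS(=O)(=O)C(F)(F)F
Why: Silyl triflate silylation of the hindered tertiary alcohol removes the free alkoxide that would trigger retro-aldol in the next step.

**Step 8**
Reactants: 8
Product: 9, {[(1S,2S)-2-ethenyl-1,3,3-trimethylcyclohexyl]oxy}triethylsilane
Conditions: Ph3PCH3Br, KHMDS, THF, −78 → 0 °C
Reagents that add atoms: methyltriphenylphosphonium bromide, C[P+](c1ccccc1)(c1ccccc1)c1ccccc1.[Br-]
Why: Wittig methylenation; addition of the small ylide to the aldehyde is faster than deprotonation of the shielded α-CH, so C2 should keep its configuration.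

### Side-chain fragment

**Step 9**
Reactants: 1, geraniol
Product: 10, tert-butyl{[(2E)-3,7-dimethylocta-2,6-dien-1-yl]oxy}diphenylsilane
Conditions: TBDPSCl, imidazole, CH2Cl2, rt
Reagents that add atoms: tert-butyl(chloro)diphenylsilane, CC(C)(C)[Si](Cl)(c1ccccc1)c1ccccc1
Why: Silyl protection of the primary allylic alcohol with a group that survives SeO2, organolithiums, Schwartz reagent and the Suzuki conditions.

**Step 10**
Reactants: 10
Product: 11, (2E,6E)-8-[(tert-butyldiphenylsilyl)oxy]-2,6-dimethylocta-2,6-dien-1-ol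
Conditions: SeO2 (cat.), t-BuOOH, salicylic acid (cat.), CH2Cl2, rt; then NaBH4, MeOH, 0 °C
Reagents that add atoms: selenium dioxide, O=[Se]=O, with tert-butyl hydroperoxide, CC(C)(C)OO, as reoxidant
Why: Sharpless-type SeO2 allylic oxidation (ene, then [2,3]-shift) is selective for the E-methyl of the terminal isopropylidene; borohydride returns any over-oxidised enal to 11.

**Step 11**
Reactants: 11
Product: 12, {[(2E,6E)-8-bromo-3,7-dimethylocta-2,6-dien-1-yl]oxy}(tert-butyl)diphenylsilane
Conditions: CBr4, PPh3, CH2Cl2, 0 °C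
Reagents that add atoms: carbon tetrabromide, BrC(Br)(Br)Br
Why: Appel bromination of the primary allylic alcohol proceeds without allylic shift or loss of E geometry.

**Step 12**
Reactants: 12
Product: 13, tert-butyl{[(2E,6E)-3,7-dimethylundeca-2,6-dien-10-yn-1-yl]oxy}diphenylsilane
Conditions: propyne, n-BuLi (2 equiv), TMEDA, THF/hexane, −78 → 0 °C; then 12, −78 °C → rt
Reagents that add atoms: propyne, CC#C
Why: SN2 alkylation of 1,3-dilithiopropyne at its more nucleophilic propargylic carbon by the primary allylic bromide gives the terminal 1,5-enyne.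

**Step 13**
Reactants: 13
Product: 14, tert-butyl{[(2E,6E)-3,7-dimethyldodeca-2,6-dien-10-yn-1-yl]oxy}diphenylsilane
Conditions: n-BuLi, THF, −78 °C; MeI, −78 °C → rt
Reagents that add atoms: iodomethane, CI
Why: Acetylide alkylation caps the alkyne with the methyl that becomes the C3' methyl of the target.

**Step 14**
Reactants: 14
Product: 15, tert-butyl{[(2E,6E,10E)-11-iodo-3,7-dimethyldodeca-2,6,10-trien-1-yl]oxy}diphenylsilane
Conditions: Cp2Zr(H)Cl (2 equiv), THF, rt → 45 °C; then I2, 0 °C
Reagents that add atoms: iodine, II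
Why: syn-Hydrozirconation with excess Schwartz reagent equilibrates Zr to the methyl-bearing alkyne carbon (about 9:1 expected), and iodinolysis with retention gives the (E)-2-iodoalkene.

### Coupling and end game

**Step 15**
Reactants: 9 and 15
Product: 16, tert-butyl{[(2E,6E,10E)-3,7,11-trimethyl-13-{(1S,2S)-2,6,6-trimethyl-2-[(triethylsilyl)oxy]cyclohexyl}trideca-2,6,10-trien-1-yl]oxy}diphenylsilane
Conditions: 9, 9-BBN, THF, rt → 50 °C; then 15, PdCl2(dppf) (10 mol %), AsPh3, Cs2CO3, DMF/H2O, rt
Reagents that add atoms: none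
Why: Anti-Markovnikov hydroboration of the only monosubstituted alkene, then B-alkyl Suzuki–Miyaura coupling with retention of the alkenyl iodide geometry, gives the E-trisubstituted C3'=C4' alkene.

**Step 16**
Reactants: 16
Product: 17, preluffariellolide A, (1S,2S)-2-[(3E,7E,11E)-13-hydroxy-3,7,11-trimethyltrideca-3,7,11-trien-1-yl]-1,3,3-trimethylcyclohexan-1-ol
Conditions: TBAF (excess), THF, rt → 50 °C
Reagents that add atoms: none
Why: Fluoride cleaves both the primary TBDPS and the tertiary TES ether without affecting the alkenes or stereocentres.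

## Compound list

1 | geraniol | CC(C)=CCC/C(C)=C/CO | starting material
2 | [(2S,3S)-3-methyl-3-(4-methylpent-3-en-1-yl)oxiran-2-yl]methanol | OC[C@@H]1O[C@@]1(C)CCC=C(C)C | intermediate
3 | (2R,3S)-3,7-dimethyl-2-(prop-1-en-2-yl)oct-6-ene-1,3-diol | OC[C@@H](C(C)=C)[C@@](C)(O)CCC=C(C)C | intermediate
4 | (1S,2R)-2-(hydroxymethyl)-1,3-dimethylcyclohex-3-en-1-ol | OC[C@H]1C(C)=CCC[C@]1(C)O | intermediate
5 | (2R,3S)-2-(hydroxymethyl)-1,3-dimethylbicyclo[4.1.0]heptan-3-ol | OC[C@H]1C2(C)CC2CC[C@]1(C)O | intermediate
6 | (1S,2R)-2-(hydroxymethyl)-1,3,3-trimethylcyclohexan-1-ol | OC[C@H]1C(C)(C)CCC[C@]1(C)O | intermediate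
7 | (1S,2S)-2-hydroxy-2,6,6-trimethylcyclohexane-1-carbaldehyde | O=C[C@H]1C(C)(C)CCC[C@]1(C)O | intermediate
8 | (1S,2S)-2,6,6-trimethyl-2-[(triethylsilyl)oxy]cyclohexane-1-carbaldehyde | O=C[C@H]1C(C)(C)CCC[C@]1(C)O[Si](CC)(CC)CC | intermediate
9 | {[(1S,2S)-2-ethenyl-1,3,3-trimethylcyclohexyl]oxy}triethylsilane | C=C[C@H]1C(C)(C)CCC[C@]1(C)O[Si](CC)(CC)CC | intermediate
10 | geranyl TBDPS ether | CC(C)=CCC/C(C)=C/CO[Si](c1ccccc1)(c1ccccc1)C(C)(C)C | intermediate
11 | (2E,6E)-8-[(tert-butyldiphenylsilyl)oxy]-2,6-dimethylocta-2,6-dien-1-ol | OC/C(C)=C/CC/C(C)=C/CO[Si](c1ccccc1)(c1ccccc1)C(C)(C)C | intermediate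
12 | (2E,6E)-8-bromo-3,7-dimethylocta-2,6-dienyl TBDPS ether | BrC/C(C)=C/CC/C(C)=C/CO[Si](c1ccccc1)(c1ccccc1)C(C)(C)C | intermediate
13 | (2E,6E)-3,7-dimethylundeca-2,6-dien-10-ynyl TBDPS ether | C#CCC/C(C)=C/CC/C(C)=C/CO[Si](c1ccccc1)(c1ccccc1)C(C)(C)C | intermediate
14 | (2E,6E)-3,7-dimethyldodeca-2,6-dien-10-ynyl TBDPS ether | CC#CCC/C(C)=C/CC/C(C)=C/CO[Si](c1ccccc1)(c1ccccc1)C(C)(C)C | intermediate
15 | (2E,6E,10E)-11-iodo-3,7-dimethyldodeca-2,6,10-trienyl TBDPS ether | C/C(I)=C\CC/C(C)=C/CC/C(C)=C/CO[Si](c1ccccc1)(c1ccccc1)C(C)(C)C | intermediate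
16 | bis-silyl ether of preluffariellolide A (13'-O-TBDPS, ring O-TES) | C/C(=C\CO[Si](c1ccccc1)(c1ccccc1)C(C)(C)C)CC/C=C(\C)CC/C=C(\C)CC[C@H]1C(C)(C)CCC[C@]1(C)O[Si](CC)(CC)CC | intermediate
17 | preluffariellolide A | C/C(=C\CO)CC/C=C(\C)CC/C=C(\C)CC[C@H]1C(C)(C)CCC[C@]1(C)O | target

## Step count and risks

Total steps: 16. Longest linear sequence: 10 (steps 1–8, 15, 16); the side-chain branch is 8 (steps 9–14, 15, 16).

Steps most likely to fail:

1. **Step 2, cuprate opening at the hindered C2.** Payne rearrangement or low reactivity could compete. Fallback: oxidise 2 to the methyl glycidate, open at the carbonyl-activated α-carbon with lithium diisopropenylcuprate, and reduce the ester with LiAlH4 to reach the same diol 3.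
2. **Step 5, regiochemistry of cyclopropane hydrogenolysis.** Cleavage of the other CH2 bond or the ring bond would give 1,2-dimethyl or ring-expanded by-products. Fallback: skip the cyclopropane and add the second methyl directly to alkene 4 by Markovnikov hydrogen-atom-transfer hydromethylation (Fe(acac)3/PhSiH3 with a formaldehyde sulfonylhydrazone).
3. **Step 14, regioselectivity of hydrozirconation.** The expected ~10% 10-iodo isomer would carry through the coupling. Fallback: drop the alkenyl iodide and form the C1'–C2' bond by sulfone alkylation: convert 6 to the C1' phenyl sulfone, alkylate its dianion with (2E,6E,10E)-12-bromofarnesyl TBDPS ether (from farnesol by silylation, SeO2, CBr4/PPh3), then desulfonylate with Na/Hg and desilylate.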